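## Retrosynthetic overview

- The route rests on ring A (C1–C5, C10): the C1 acetoxy oxygen and the lactone methylene C20 are cis, C20 sits on the quaternary spiro carbon C10, and C10 is β to the C6 carboxyl on C5. A CH2 radical tied through silicon to the C1 oxygen can therefore add to C10 of a C5=C10 enoate and place C20 on the required face.
- Target 25 ⇐ tert-butyl ester 24 ⇐ 16-methylene-15-ketone 23 ⇐ ring D by palladium-mediated closure of C16 onto C13 of a ring C alkene (22) ⇐ ring C by Diels–Alder addition of butadiene to the C8=C9 alkylidene β-keto lactone 18.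
- 18 ⇐ acetoacetylation of C20–OH and Knoevenagel closure onto the C9 aldehyde ⇐ diol 12 ⇐ Tamao oxidation of oxasilolane 11 ⇐ 5-exo radical cyclisation of bromomethylsilyl ether 10.
- 10 ⇐ CBS reduction of enone 7 ⇐ β-cyclocitral 1 (oxidation, esterification, allylic oxidation, bromination, etherification).
- Ring order: ring A (from 1), temporary oxasilolane, δ-lactone, ring C, ring D.

Key step: step 8

Remark: ent-kaurane numbering is used for every intermediate (C1 acetoxy carbon, C4 gem-dimethyl carbon, C5 with carboxyl C6, spiro C10, lactone C20H2–O–C7(=O), C8, C9, ring C C11–C14, ketone C15, C16 with methyl C17), and diketene and buta-1,3-diene are taken as commercial.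

## Route

Step 1
Reactants: 1 β-cyclocitral (2,6,6-trimethylcyclohex-1-ene-1-carbaldehyde)
Product: 2 β-cyclogeranic acid (2,6,6-trimethylcyclohex-1-ene-1-carboxylic acid)
Conditions: NaClO2, NaH2PO4, 2-methylbut-2-ene, tBuOH/H2O, rt
Reagents that add atoms: sodium chlorite, [Na+].[O-]Cl=O
Why: Pinnick oxidation converts the hindered conjugated aldehyde to the acid without touching the tetrasubstituted alkene, the hypochlorous acid by-product being trapped by 2-methylbut-2-ene.

Step 2
Reactants: 2 β-cyclogeranic acid
Product: 3 tert-butyl 2,6,6-trimethylcyclohex-1-ene-1-carboxylate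
Conditions: tert-butyl 2,2,2-trichloroacetimidate (2 equiv), BF3·OEt2 (cat.), cyclohexane/CH2Cl2, rt
Reagents that add atoms: tert-butyl 2,2,2-trichloroacetimidate, CC(C)(C)OC(=N)C(Cl)(Cl)Cl
Why: Acid-catalysed O-tert-butylation transfers a tert-butyl cation to the carboxyl oxygen, so the shielding of the acyl carbon by C4 and C10 does not matter.

Step 3
Reactants: 3 tert-butyl 2,6,6-trimethylcyclohex-1-ene-1-carboxylate
Product: 4 tert-butyl 2,6,6-trimethyl-3-oxocyclohex-1-ene-1-carboxylate (ketone at C1)
Conditions: tBuOOH (70% aq., 5 equiv), Rh2(cap)4 (dirhodium tetracaprolactamate, 1 mol %), K2CO3 (0.5 equiv), CH2Cl2, rt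
Reagents that add atoms: tert-butyl hydroperoxide, CC(C)(C)OO
Why: Radical allylic oxidation attacks the secondary ring CH2 at C1, which is γ to the ester, in preference to the C10 methyl, and gives the γ-keto enoate as is usual for cyclogeranate-type rings.

Step 4
Reactants: 4 tert-butyl 2,6,6-trimethyl-3-oxocyclohex-1-ene-1-carboxylate
Product: 5 tert-butyl 2-(bromomethyl)-6,6-dimethyl-3-oxocyclohex-1-ene-1-carboxylate (bromide at C9)
Conditions: N-bromosuccinimide (1.05 equiv), visible light, NaHCO3, PhCF3, 20 °C; used at once
Reagents that add atoms: N-bromosuccinimide, O=C1CCC(=O)N1Br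
Why: Wohl–Ziegler bromination takes the C10 methyl because it is the only allylic C–H left (the γ-position of the enoate, the other γ-carbon C4 being quaternary), and running it with light at ambient temperature limits thermal closure of the γ-bromo tert-butyl enoate to a butenolide.

Step 5
Reactants: 5 tert-butyl 2-(bromomethyl)-6,6-dimethyl-3-oxocyclohex-1-ene-1-carboxylate; 6 4-methoxybenzyl alcohol
Product: 7 tert-butyl 2-[(4-methoxybenzyloxy)methyl]-6,6-dimethyl-3-oxocyclohex-1-ene-1-carboxylate
Conditions: 6 (1.5 equiv), NaH (1.4 equiv), THF, 0 °C; then 5, THF, −40 → 0 °C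
Reagents that add atoms: none
Why: Williamson ether synthesis by SN2 displacement of the primary allylic bromide under non-ionising conditions, which avoids participation of the neighbouring ester carbonyl that silver-assisted ionisation would invite.

Step 6
Reactants: 7 tert-butyl 2-[(4-methoxybenzyloxy)methyl]-6,6-dimethyl-3-oxocyclohex-1-ene-1-carboxylate
Product: 8 tert-butyl (3S)-3-hydroxy-2-[(4-methoxybenzyloxy)methyl]-6,6-dimethylcyclohex-1-ene-1-carboxylate (C1 S)
Conditions: (R)-2-methyl-CBS-oxazaborolidine (C18H20BNO, 0.2 equiv), BH3·SMe2 (0.7 equiv), THF, −20 °C; MeOH, then aqueous work-up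
Reagents that add atoms: none
Why: In this CBS reduction the α-substituted alkenyl carbon C10 acts as the large group and the C2 methylene as the small one, so the (R)-catalyst should deliver hydride 1,2 to give the (S)-alcohol at C1.

Step 7
Reactants: 8 (S)-allylic alcohol; 9 (bromomethyl)chlorodimethylsilane
Product: 10 (bromomethyl)dimethylsilyl ether of 8
Conditions: Et3N (1.5 equiv), 4-(dimethylamino)pyridine (cat.), CH2Cl2, 0 °C; rapid filtration, used without storage
Reagents that add atoms: none
Why: O-silylation at the Si–Cl bond is fast and leaves the C–Br bond untouched, and the hydrolytically labile ether is carried forward directly.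

Step 8
Reactants: 10 (bromomethyl)dimethylsilyl ether of 8
Product: 11 cis-fused oxasilolane of ring A (O1–SiMe2–C20H2–C10; C10 quaternary with the CH2OPMB arm C9 trans to O1; C5 ester cis to C20)
Conditions: Bu3SnH (1.3 equiv, syringe pump over 6 h), azobisisobutyronitrile (0.2 equiv), benzene, 80 °C, 0.01 M
Reagents that add atoms: none
Why: Bu3Sn• abstracts bromine to give a nucleophilic α-silyl methyl radical that adds to C10, the β-carbon of the C5=C10 enoate, and the ester-stabilised C5 radical is then reduced by Bu3SnH; the closest known reaction type is the radical cyclisation of (bromomethyl)dimethylsilyl ethers of allylic alcohols used for syn hydroxymethylation. The oxasilolane (O1–Si–C20–C10–C1) closes in the 5-exo-trig mode, because the 6-endo mode would need attack at C5, the polarity-mismatched α-carbon flanked by the gem-dimethyl carbon C4. C10 is set by the tether: the O–Si–CH2 link from the (S)-configured C1 reaches only the face of C10 on which the C1 oxygen lies, so C20 and O1 become cis and the C9 arm goes to the other face. C5 is set by hydrogen transfer from the stannane to the face opposite the new C10–C20 bond (overall anti addition across the former alkene), which leaves the ester equatorial and cis to C20. That arrangement is also the more stable one, so a minor C5 epimer could be converged with KOtBu in tBuOH. The step needs attack at C10 over C5 and cyclisation faster than direct reduction; the first is secured by enoate polarity and ring size, the second by high dilution and slow stannane addition.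

Step 9
Reactants: 11 cis-fused oxasilolane
Product: 12 diol (C1–OH and C20–OH cis; C9–OPMB; C5 tert-butyl ester cis to C20)
Conditions: 30% H2O2, KF, KHCO3, THF/MeOH (1:1), rt
Reagents that add atoms: hydrogen peroxide, OO
Why: Tamao oxidation converts the C20–Si bond into C20–OH with retention by peroxide attack at the alkoxy-activated silicon and 1,2-shift of C20 to oxygen, releases the C1 hydroxyl, and should spare the hindered tert-butyl ester in the bicarbonate medium.

Step 10
Reactants: 12 diol; 13 diketene (4-methyleneoxetan-2-one)
Product: 14 C20 acetoacetate of 12 (C1–OH free)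
Conditions: 13 (1.05 equiv), 4-(dimethylamino)pyridine (5 mol %), CH2Cl2, −20 → 0 °C
Reagents that add atoms: none
Why: Amine-catalysed ring-opening of diketene (acetoacetylation) by the primary C20 hydroxyl is expected to outpace reaction at the secondary C1 hydroxyl, which is flanked by the quaternary C10, at low temperature with one equivalent of reagent.

Step 11
Reactants: 14 C20 acetoacetate
Product: 15 C1 acetate of 14
Conditions: Ac2O, pyridine, 4-(dimethylamino)pyridine (cat.), CH2Cl2, rt
Reagents that add atoms: acetic anhydride, CC(=O)OC(C)=O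
Why: Catalysed acetylation of the remaining secondary hydroxyl installs the C1 acetate of the target early, which is allowed because no later step uses a strong base or nucleophile.

Step 12
Reactants: 15 C1 acetate
Product: 16 C9 primary alcohol (PMB removed)
Conditions: DDQ (1.3 equiv), CH2Cl2/pH 7 phosphate buffer (10:1), 0 °C; taken on at once
Reagents that add atoms: none
Why: Oxidative cleavage of the electron-rich benzyl ether by DDQ (hydride abstraction, then hydrolysis of the hemiacetal) frees the C9 hydroxyl without affecting the esters, and immediate use avoids 1,3-migration of the acetoacetyl group from O20 to O9.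

Step 13
Reactants: 16 C9 primary alcohol
Product: 18 spiro alkylidene β-keto lactone (3-acetyl-5,6-dihydro-2H-pyran-2-one spiro-fused to ring A at C10; C8=C9), via C9 aldehyde 17 (not isolated)
Conditions: Dess–Martin periodinane (1.3 equiv), NaHCO3, CH2Cl2, 0 °C → rt; filtration; then piperidine (0.2 equiv), AcOH (0.2 equiv), 4 Å MS, CH2Cl2, rt
Reagents that add atoms: none
Why: Oxidation gives the non-enolisable neopentyl aldehyde at C9 and amine-catalysed intramolecular Knoevenagel condensation with the acetoacetate methylene C8 closes the six-membered lactone, β-elimination being impossible because C10 is quaternary.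

Step 14
Reactants: 18 spiro alkylidene β-keto lactone; 19 buta-1,3-diene
Product: 20 Diels–Alder adduct (ring C cyclohexene with C12=C13, cis-fused to the lactone; C8 acetyl cis to H9; C11 on the C1 side of C10)
Conditions: 19 (10 equiv), ZnCl2 (1.5 equiv), CH2Cl2/Et2O, 0 °C → rt, sealed tube
Reagents that add atoms: none
Why: Chelation of the β-keto lactone by ZnCl2 activates the C8=C9 dienophile for a suprafacial Diels–Alder reaction that forms C9–C11 and C8–C14 together, and the diene is expected to approach C9 past the small C1 acetoxy flank instead of the C5 tert-butoxycarbonyl flank, which sets C8 and C9 relative to C10.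

Step 15
Reactants: 20 Diels–Alder adduct
Product: 21 tert-butyldimethylsilyl enol ether of the C15 methyl ketone (C15(OTBS)=C16H2)
Conditions: TBSOTf (1.2 equiv), Et3N (2 equiv), CH2Cl2, −78 → 0 °C
Reagents that add atoms: tert-butyldimethylsilyl trifluoromethanesulfonate, CC(C)(C)[Si](C)(C)OS(=O)(=O)C(F)(F)F
Why: Soft enolisation silylates the methyl ketone on its only enolisable side (C16, since C8 is quaternary) faster than the esters can react.

Step 16
Reactants: 21 silyl enol ether
Product: 22 tetracyclic ketone (bicyclo[3.2.1]octene: C16–C13 bond formed, C15 ketone, C11=C12)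
Conditions: Pd(OAc)2 (10 mol %), O2 (1 atm), DMSO, 45 °C
Reagents that add atoms: none
Why: Palladium-mediated cycloalkenylation of a methyl ketone silyl enol ether (the ring-forming relative of the Saegusa oxidation) proceeds through the enolate of divalent palladium, syn insertion of C12=C13 in the 5-exo mode and β-hydride elimination toward C11, C13 being fixed because C16 can reach only the face of ring C that carries C15, while O2 reoxidises zerovalent palladium.

Step 17
Reactants: 22 tetracyclic ketone
Product: 23 16-methylene-15-ketone (C16=C17H2)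
Conditions: paraformaldehyde (5 equiv), N-methylanilinium trifluoroacetate (2 equiv), THF, 65 °C
Reagents that add atoms: formaldehyde (as paraformaldehyde), C=O
Why: Mannich-type α-methylenation (iminium addition, then loss of the amine) occurs at C16, the only enolisable position of the C15 ketone.

Step 18
Reactants: 23 16-methylene-15-ketone
Product: 24 tert-butyl ester of the target (ring C saturated; C17 methyl on the side of the C9–C11–C12 bridge)
Conditions: H2 (1 atm), Pd/C (10% palladium on carbon), EtOAc, rt
Reagents that add atoms: none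
Why: Catalytic hydrogenation saturates C11=C12 and reduces the exocyclic enone from the exposed exo face of ring D, away from the C9–C11–C12 bridge, which places the C17 methyl on the side of that bridge as in the target.

Step 19
Reactants: 24 tert-butyl ester of the target
Product: 25 target acid CNP0161834.1
Conditions: CF3CO2H/CH2Cl2 (1:4), 0 °C, short reaction time
Reagents that add atoms: none
Why: Acidolysis of the tert-butyl ester through the tert-butyl cation frees the C6 acid, while acetate, δ-lactone and the C16 centre should survive brief cold acid.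

## Compound list

1 | β-cyclocitral | CC1=C(C=O)C(C)(C)CCC1 | starting material
2 | β-cyclogeranic acid | CC1=C(C(=O)O)C(C)(C)CCC1 | intermediate
3 | tert-butyl 2,6,6-trimethylcyclohex-1-ene-1-carboxylate | CC1=C(C(=O)OC(C)(C)C)C(C)(C)CCC1 | intermediate
4 | tert-butyl 2,6,6-trimethyl-3-oxocyclohex-1-ene-1-carboxylate | CC1=C(C(=O)OC(C)(C)C)C(C)(C)CCC1=O | intermediate
5 | tert-butyl 2-(bromomethyl)-6,6-dimethyl-3-oxocyclohex-1-ene-1-carboxylate | BrCC1=C(C(=O)OC(C)(C)C)C(C)(C)CCC1=O | intermediate
6 | 4-methoxybenzyl alcohol | COc1ccc(CO)cc1 | starting material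
7 | tert-butyl 2-[(4-methoxybenzyloxy)methyl]-6,6-dimethyl-3-oxocyclohex-1-ene-1-carboxylate | COc1ccc(COCC2=C(C(=O)OC(C)(C)C)C(C)(C)CCC2=O)cc1 | intermediate
8 | tert-butyl (3S)-3-hydroxy-2-[(4-methoxybenzyloxy)methyl]-6,6-dimethylcyclohex-1-ene-1-carboxylate | COc1ccc(COCC2=C(C(=O)OC(C)(C)C)C(C)(C)CC[C@@H]2O)cc1 | intermediate
9 | (bromomethyl)chlorodimethylsilane | C[Si](C)(Cl)CBr | starting material
10 | (bromomethyl)dimethylsilyl ether of 8 (key-step precursor) | COc1ccc(COCC2=C(C(=O)OC(C)(C)C)C(C)(C)CC[C@@H]2O[Si](C)(C)CBr)cc1 | intermediate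
11 | cis-fused oxasilolane with quaternary C10 (key-step product) | COc1ccc(COC[C@]23C[Si](C)(C)O[C@H]2CCC(C)(C)[C@H]3C(=O)OC(C)(C)C)cc1 | intermediate
12 | ring A diol (C1–OH, C20–OH cis; C9–OPMB; C5 ester cis to C20) | COc1ccc(COC[C@]2(CO)[C@@H](O)CCC(C)(C)[C@H]2C(=O)OC(C)(C)C)cc1 | intermediate
13 | diketene | C=C1CC(=O)O1 | starting material
14 | C20 acetoacetate of 12 | COc1ccc(COC[C@]2(COC(=O)CC(C)=O)[C@@H](O)CCC(C)(C)[C@H]2C(=O)OC(C)(C)C)cc1 | intermediate
15 | C1 acetate of 14 | COc1ccc(COC[C@]2(COC(=O)CC(C)=O)[C@@H](OC(C)=O)CCC(C)(C)[C@H]2C(=O)OC(C)(C)C)cc1 | intermediate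
16 | C9 primary alcohol | OC[C@]1(COC(=O)CC(C)=O)[C@@H](OC(C)=O)CCC(C)(C)[C@H]1C(=O)OC(C)(C)C | intermediate
17 | C9 aldehyde (not isolated) | O=C[C@]1(COC(=O)CC(C)=O)[C@@H](OC(C)=O)CCC(C)(C)[C@H]1C(=O)OC(C)(C)C | intermediate
18 | spiro alkylidene β-keto lactone (C8=C9) | CC(=O)O[C@H]1CCC(C)(C)[C@@H](C(=O)OC(C)(C)C)[C@@]12COC(=O)C(C(C)=O)=C2 | intermediate
19 | buta-1,3-diene | C=CC=C | starting material
20 | Diels–Alder adduct (ring C, C12=C13, 8-acetyl) | CC(=O)O[C@H]1CCC(C)(C)[C@@H](C(=O)OC(C)(C)C)[C@@]12COC(=O)[C@@]3(C(C)=O)CC=CC[C@@H]23 | intermediate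
21 | tert-butyldimethylsilyl enol ether of 20 | CC(=O)O[C@H]1CCC(C)(C)[C@@H](C(=O)OC(C)(C)C)[C@@]12COC(=O)[C@@]3(C(=C)O[Si](C)(C)C(C)(C)C)CC=CC[C@@H]23 | intermediate
22 | tetracyclic ketone (bicyclo[3.2.1]octene, C11=C12, C15 ketone) | CC(=O)O[C@H]1CCC(C)(C)[C@@H](C(=O)OC(C)(C)C)[C@@]12COC(=O)[C@@]13C[C@@H](C=C[C@H]12)CC3=O | intermediate
23 | 16-methylene-15-ketone | CC(=O)O[C@H]1CCC(C)(C)[C@@H](C(=O)OC(C)(C)C)[C@@]12COC(=O)[C@@]13C[C@@H](C=C[C@H]12)C(=C)C3=O | intermediate
24 | tert-butyl ester of the target | CC(=O)O[C@H]1CCC(C)(C)[C@@H](C(=O)OC(C)(C)C)[C@@]12COC(=O)[C@@]13C[C@@H](CC[C@H]12)[C@@H](C)C3=O | intermediate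
25 | CNP0161834.1 | CC(=O)O[C@H]1CCC(C)(C)[C@@H](C(=O)O)[C@@]12COC(=O)[C@@]13C[C@@H](CC[C@H]12)[C@@H](C)C3=O | target

## Step count and risks

Total step count: 19. Longest linear sequence: 19 steps (from 1 to 25).

Steps most likely to fail:

1. Step 8 (radical cyclisation).
   - Risk: the α-silyl radical may be reduced by the stannane, or the Si–O link lost, before it closes onto the fully substituted C10; hydrogen transfer to C5 may also be less face-selective than expected.
   - Fallback: this sets out from 8, replaces the silicon tether by an acetal tether with later excision of one carbon, and returns at 12. Alcohol 8 with ethyl vinyl ether and N-bromosuccinimide should give the mixed bromoacetal F1 (epimers at the acetal carbon). Bu3SnH with azobisisobutyronitrile (Ueno–Stork cyclisation) should close the primary alkyl radical 5-exo onto C10 to the cis-fused 2-ethoxytetrahydrofuran F2. TMSOTf with iPr2NEt removes ethanol to give the dihydrofuran F3. OsO4 (cat.) with NaIO4 cleaves the enol ether double bond to the C20 aldehyde C1 formate F4. NaBH4 in methanol reduces the aldehyde and the formate is lost by methanolysis, which gives diol 12.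

2. Step 14 (Diels–Alder reaction).
   - Risk: cycloaddition at the neopentyl C9 may be sluggish, so that butadiene oligomerises or the acyl lactone reacts as a heterodiene, and discrimination between the C1 and C5 flanks may be incomplete.
   - Fallback: this sets out from 18, uses an uncatalysed cycloaddition with an activated diene followed by reductive removal of the extra oxygen, and returns at 20. Lactone 18 with 2-(trimethylsilyloxy)buta-1,3-diene in toluene at moderate temperature should bond the diene CH2 next to the silyloxy carbon to C9, giving the silyl enol ether adduct F5 (C12–OSiMe3, C12=C13). CsF with N-phenyl-bis(trifluoromethanesulfonimide) converts it regiospecifically into the enol triflate F6. Pd(OAc)2 with PPh3, formic acid and Bu3N replaces the triflate by hydrogen and gives 20.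

3. Step 16 (palladium-mediated ring D closure).
   - Risk: insertion may occur at C12 (bicyclo[2.2.2]octane) instead of C13, the enol ether may simply be desilylated because the acetyl group must sit axial on ring C, or a palladium hydride may move the ring C double bond.
   - Fallback: this is a polar, regiochemically fixed closure that sets out from 18 through the adduct F5 described under step 14 and returns at 22. N-bromosuccinimide brominates the silyl enol ether at C13 to give the α-bromo ketone F7 (C13 epimers, which interconvert through the C12 enol). KOtBu in THF at low temperature forms the C16 enolate of the methyl ketone, which displaces bromide at C13 to give the bridged 12,15-diketone F8. NaBH4 at −78 °C should reduce the less hindered C12 ketone to the alcohol F9 (either C12 epimer serves). Burgess reagent dehydrates it toward C11 only, since C13 is a bridgehead, and gives 22.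

## Further compounds

F1 | step 8 | bromoacetal of 8 (2-bromo-1-ethoxyethyl ether at O1) | COc1ccc(COCC2=C(C(=O)OC(C)(C)C)C(C)(C)CC[C@@H]2OC(CBr)OCC)cc1
F2 | step 8 | cis-fused 2-ethoxytetrahydrofuran (C20 bonded to C10) | COc1ccc(COC[C@]23CC(OCC)O[C@H]2CCC(C)(C)[C@H]3C(=O)OC(C)(C)C)cc1
F3 | step 8 | cis-fused dihydrofuran (enol ether) | COc1ccc(COC[C@]23C=CO[C@H]2CCC(C)(C)[C@H]3C(=O)OC(C)(C)C)cc1
F4 | step 8 | C20 aldehyde C1 formate | COc1ccc(COC[C@]2(C=O)[C@@H](OC=O)CCC(C)(C)[C@H]2C(=O)OC(C)(C)C)cc1
F5 | step 14 | silyl enol ether Diels–Alder adduct (C12–OSiMe3, C12=C13) | CC(=O)O[C@H]1CCC(C)(C)[C@@H](C(=O)OC(C)(C)C)[C@@]12COC(=O)[C@@]3(C(C)=O)CC=C(O[Si](C)(C)C)C[C@@H]23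
F6 | step 14 | enol triflate (C12–OTf, C12=C13) | CC(=O)O[C@H]1CCC(C)(C)[C@@H](C(=O)OC(C)(C)C)[C@@]12COC(=O)[C@@]3(C(C)=O)CC=C(OS(=O)(=O)C(F)(F)F)C[C@@H]23
F7 | step 16 | 13-bromo-12-ketone (C13 epimers) | CC(=O)O[C@H]1CCC(C)(C)[C@@H](C(=O)OC(C)(C)C)[C@@]12COC(=O)[C@@]3(C(C)=O)CC(Br)C(=O)C[C@@H]23
F8 | step 16 | bridged 12,15-diketone | CC(=O)O[C@H]1CCC(C)(C)[C@@H](C(=O)OC(C)(C)C)[C@@]12COC(=O)[C@@]13C[C@@H](C(=O)C[C@H]12)CC3=O
F9 | step 16 | 12-hydroxy-15-ketone (C12 epimers) | CC(=O)O[C@H]1CCC(C)(C)[C@@H](C(=O)OC(C)(C)C)[C@@]12COC(=O)[C@@]13C[C@@H](C(O)C[C@H]12)CC3=O
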